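The two acid partners are joined at the mid-chain CH2–CH2 bond by a mixed Kolbe electrolysis; the route has 6 steps and uses known reaction types throughout.

Everything rests on cutting the undecyl tether in its middle, between the sixth CH2 counted from ring carbon C2 of the 4H-pyran-4-one and the fifth CH2 counted from the acetate oxygen. This bond is flanked only by unbranched methylenes and is remote from both functional ends, so it is formed in one operation by a mixed Kolbe electrolysis: anodic decarboxylation of 7-(6-methoxy-3,5-dimethyl-4-oxo-4H-pyran-2-yl)heptanoic acid and of 6-acetoxyhexanoic acid gives two primary alkyl radicals of like polarity that combine, both carboxyl handles leaving as CO2. The pyranone acid comes from γ-acylation of a β-keto ester dianion, lactonisation to a 4-hydroxy-2-pyranone and regioselective O-methylation.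

Key step: step 6

Remark: the target has no stereocentre and no stereogenic double bond; it is achiral, so the structure given is its only stereoisomer and no step has to control configuration.

Step 1
Reactants: 1 methyl 2-methyl-3-oxopentanoate; 2 8-methoxy-8-oxooctanoic acid (monomethyl suberate)
Product: 5 dimethyl 2,4-dimethyl-3,5-dioxododecanedioate, via acyl imidazole 3 (not isolated), via dilithium dianion 4 (not isolated)
Conditions: 2, CDI (1.05 equiv), THF, rt (gives 3); separately 1 (3.2 equiv), LDA (6.4 equiv), THF, 0 °C (gives 4); 3 added to 4 at −78 °C, then to 0 °C; aq. HCl work-up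
Reagents that add atoms: none
Why: Crossed Claisen condensation at the γ-carbon of a β-keto ester dianion: the terminal carbanion of 4 is its most nucleophilic site and attacks the acyl imidazole 3, which is far more electrophilic than the remote methyl ester, while the surplus dianion absorbs the imidazole N–H and the acidic proton of the product, whose two labile stereocentres (diastereomer and enol mixture) disappear in step 2.

Step 2
Reactants: 5 dimethyl 2,4-dimethyl-3,5-dioxododecanedioate
Product: 6 methyl 7-(4-hydroxy-3,5-dimethyl-2-oxo-2H-pyran-6-yl)heptanoate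
Conditions: DBU (2 equiv), toluene, 60 °C; 1 M HCl work-up
Reagents that add atoms: none
Why: Base-mediated lactonisation (intramolecular O-acylation, 6-exo-trig): the C5 enolate oxygen attacks the C1 methyl ester, methoxide leaves and the ring tautomerises to the aromatic 4-hydroxy-2-pyranone, the remote ester having no favourable ring to close and the methanol set free being identical with its own alcohol part.

Step 3
Reactants: 6 methyl 7-(4-hydroxy-3,5-dimethyl-2-oxo-2H-pyran-6-yl)heptanoate
Product: 8 methyl 7-(6-methoxy-3,5-dimethyl-4-oxo-4H-pyran-2-yl)heptanoate, via pyrylium triflate 7 (not isolated)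
Conditions: MeOTf (1.5 equiv), CH2Cl2, 0 °C to rt; then sat. aq. NaHCO3
Reagents that add atoms: methyl trifluoromethanesulfonate, COS(=O)(=O)C(F)(F)F
Why: Regioselective O-methylation of a neutral 4-hydroxy-2-pyranone with a hard methylating agent and no base: the lactone carbonyl oxygen is the most nucleophilic site, its methylation gives the aromatic 4-hydroxy-2-methoxypyrylium ion 7, and loss of the O4 proton on bicarbonate work-up leaves the 2-methoxy-4-pyranone rather than the isomeric 4-methoxy-2-pyranone that basic alkylation favours.

Step 4
Reactants: 8 methyl 7-(6-methoxy-3,5-dimethyl-4-oxo-4H-pyran-2-yl)heptanoate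
Product: 9 7-(6-methoxy-3,5-dimethyl-4-oxo-4H-pyran-2-yl)heptanoic acid
Conditions: LiOH·H2O (2 equiv), THF/H2O 3:1, 0 °C to rt; then 1 M HCl to pH 3–4 at 0 °C
Reagents that add atoms: lithium hydroxide, [Li+].[OH-]
Why: Saponification (BAc2 ester hydrolysis): the unhindered primary alkanoate methyl ester should be hydrolysed by cold aqueous LiOH much faster than hydroxide adds to the fully substituted, donor-substituted pyranone ring, and brief cold acidification liberates the acid without hydrolysing the ring methoxy group.

Step 5
Reactants: 10 6-hydroxyhexanoic acid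
Product: 12 6-acetoxyhexanoic acid, via mixed anhydride 11 (not isolated)
Conditions: Ac2O (2.5 equiv), pyridine, DMAP (cat.), 0 °C to rt; then H2O, rt; 1 M HCl work-up
Reagents that add atoms: acetic anhydride, CC(=O)OC(C)=O
Why: DMAP-catalysed acetylation of the primary alcohol; the carboxyl group is converted in passing into the mixed anhydride 11, which the aqueous pyridine quench hydrolyses back to the free acid.

Step 6
Reactants: 9 7-(6-methoxy-3,5-dimethyl-4-oxo-4H-pyran-2-yl)heptanoic acid; 12 6-acetoxyhexanoic acid (6 equiv)
Product: 13 11-(6-methoxy-3,5-dimethyl-4-oxo-4H-pyran-2-yl)undecyl acetate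
Conditions: KOH (5 mol % of total CO2H), MeOH, undivided cell, smooth Pt anode and Pt cathode, constant current ca. 0.2 A cm−2, 35–40 °C, ca. 1.3 F per mol of total acid, stopped while still faintly acidic
Reagents that add atoms: none
Why: Mixed Kolbe electrolysis: both carboxylates are oxidised by one electron at the platinum anode and lose CO2 to give the unstabilised primary radicals 6-(6-methoxy-3,5-dimethyl-4-oxo-4H-pyran-2-yl)hexyl and 5-acetoxypentyl, which combine in the dense radical layer at the electrode to form the CH2–CH2 bond. The closest known reaction type is the cross-Kolbe coupling of an alkanoic acid with an excess of an ω-acetoxyalkanoic acid, a classical entry to long-chain alkyl acetates. No ring is closed and no stereocentre is formed. The step needs cross-coupling over homo-coupling, which the six-fold excess of the cheap acid 12 secures statistically for the valuable acid 9, the non-polar symmetrical by-product 1,10-diacetoxydecane being removed by chromatography. It also needs the radical and not the carbocation pathway, which is secured because both radical carbons are unbranched CH2 groups without α-heteroatom and the electrolysis runs at high current density on smooth platinum in weakly acidic methanol. The electron-poor, fully substituted pyranone ring and the acetate lie five or six CH2 groups away from the radical centres, so anodic oxidation of the ring under the carboxylate layer, cathodic reduction (hydrogen evolves on platinum instead) and radical cyclisation or intramolecular hydrogen transfer should not compete with coupling.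

Compound list
1 | methyl 2-methyl-3-oxopentanoate | COC(=O)C(C)C(=O)CC | starting material
2 | 8-methoxy-8-oxooctanoic acid (monomethyl suberate) | COC(=O)CCCCCCC(=O)O | starting material
3 | methyl 8-(1H-imidazol-1-yl)-8-oxooctanoate | COC(=O)CCCCCCC(=O)n1ccnc1 | intermediate
4 | dilithium dianion (bis-enolate) of methyl 2-methyl-3-oxopentanoate | [Li+].[Li+].COC([O-])=C(C)C([O-])=CC | intermediate
5 | dimethyl 2,4-dimethyl-3,5-dioxododecanedioate | COC(=O)C(C)C(=O)C(C)C(=O)CCCCCCC(=O)OC | intermediate
6 | methyl 7-(4-hydroxy-3,5-dimethyl-2-oxo-2H-pyran-6-yl)heptanoate | COC(=O)CCCCCCc1oc(=O)c(C)c(O)c1C | intermediate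
7 | 4-hydroxy-2-methoxy-6-(7-methoxy-7-oxoheptyl)-3,5-dimethylpyrylium trifluoromethanesulfonate | COC(=O)CCCCCCc1[o+]c(OC)c(C)c(O)c1C.[O-]S(=O)(=O)C(F)(F)F | intermediate
8 | methyl 7-(6-methoxy-3,5-dimethyl-4-oxo-4H-pyran-2-yl)heptanoate | COC(=O)CCCCCCc1oc(OC)c(C)c(=O)c1C | intermediate
9 | 7-(6-methoxy-3,5-dimethyl-4-oxo-4H-pyran-2-yl)heptanoic acid | OC(=O)CCCCCCc1oc(OC)c(C)c(=O)c1C | intermediate
10 | 6-hydroxyhexanoic acid | OCCCCCC(=O)O | starting material
11 | acetic 6-acetoxyhexanoic anhydride | CC(=O)OCCCCCC(=O)OC(C)=O | intermediate
12 | 6-acetoxyhexanoic acid | CC(=O)OCCCCCC(=O)O | intermediate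
13 | 11-(6-methoxy-3,5-dimethyl-4-oxo-4H-pyran-2-yl)undecyl acetate | COc1oc(CCCCCCCCCCCOC(C)=O)c(C)c(=O)c1C | target

Total step count: 6
Longest linear sequence: 5 steps (steps 1, 2, 3, 4 and 6; step 5 is the one-step side branch)

Steps most likely to fail

Step 6. The cross-coupling may be swamped by statistical homo-coupling, or the radicals or the pyranone ring may be over-oxidised at the anode, so that little cross product forms. The fallback sets out from 9 (together with 12) and comes back at 13. Both acids are esterified with N-hydroxyphthalimide (DIC, cat. DMAP, CH2Cl2) to the redox-active esters 1,3-dioxoisoindolin-2-yl 7-(6-methoxy-3,5-dimethyl-4-oxo-4H-pyran-2-yl)heptanoate F1 and 1,3-dioxoisoindolin-2-yl 6-acetoxyhexanoate F2. These are joined by a nickel-electrocatalytic doubly decarboxylative C(sp3)–C(sp3) cross-coupling (NiCl2·6H2O with a terpyridine ligand, AgNO3, Mg sacrificial anode, carbon cathode, NMP, rt, F2 in three-fold excess). This reductive process exposes neither partner to an anode at high potential and forms the same CH2–CH2 bond.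

Step 1. The C-acylation may stay incomplete through proton transfer (enolisation of the acyl imidazole, quenching of the dianion), or the dianion may attack the remote methyl ester. The fallback sets out from 1 (as its dianion 4) and comes back at 5. Aldol addition of 4 to commercial methyl 8-oxooctanoate (THF, −78 °C) should give dimethyl 5-hydroxy-2,4-dimethyl-3-oxododecanedioate F3 as a diastereomer mixture; the aldehyde is far more electrophilic than either ester and the alkoxide formed does not consume a second dianion. Dess–Martin oxidation (CH2Cl2, rt) then gives 5.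

Step 4. Hydroxide may add to the methoxy-bearing ring carbon C6 of the pyranone, with loss of methoxide or ring opening, in competition with saponification. The fallback sets out from 1 (as its dianion 4) and comes back at 9; it carries the carboxyl group as a tert-butyl ester that is removed by acid. Commercial 8-(tert-butoxy)-8-oxooctanoic acid is activated with CDI to tert-butyl 8-(1H-imidazol-1-yl)-8-oxooctanoate F4. Acylation of 4 gives 12-tert-butyl 1-methyl 2,4-dimethyl-3,5-dioxododecanedioate F5. DBU in toluene gives tert-butyl 7-(4-hydroxy-3,5-dimethyl-2-oxo-2H-pyran-6-yl)heptanoate F6. MeOTf with 2,6-di-tert-butyl-4-methylpyridine as proton scavenger in CH2Cl2 gives tert-butyl 7-(6-methoxy-3,5-dimethyl-4-oxo-4H-pyran-2-yl)heptanoate F7. TFA in CH2Cl2 at rt then cleaves the tert-butyl ester to 9 without any hydroxide.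

Further compounds
F1 | step 6 | 1,3-dioxoisoindolin-2-yl 7-(6-methoxy-3,5-dimethyl-4-oxo-4H-pyran-2-yl)heptanoate | COc1oc(CCCCCCC(=O)ON2C(=O)c3ccccc3C2=O)c(C)c(=O)c1C
F2 | step 6 | 1,3-dioxoisoindolin-2-yl 6-acetoxyhexanoate | CC(=O)OCCCCCC(=O)ON1C(=O)c2ccccc2C1=O
F3 | step 1 | dimethyl 5-hydroxy-2,4-dimethyl-3-oxododecanedioate | COC(=O)C(C)C(=O)C(C)C(O)CCCCCCC(=O)OC
F4 | step 4 | tert-butyl 8-(1H-imidazol-1-yl)-8-oxooctanoate | CC(C)(C)OC(=O)CCCCCCC(=O)n1ccnc1
F5 | step 4 | 12-tert-butyl 1-methyl 2,4-dimethyl-3,5-dioxododecanedioate | COC(=O)C(C)C(=O)C(C)C(=O)CCCCCCC(=O)OC(C)(C)C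
F6 | step 4 | tert-butyl 7-(4-hydroxy-3,5-dimethyl-2-oxo-2H-pyran-6-yl)heptanoate | CC(C)(C)OC(=O)CCCCCCc1oc(=O)c(C)c(O)c1C
F7 | step 4 | tert-butyl 7-(6-methoxy-3,5-dimethyl-4-oxo-4H-pyran-2-yl)heptanoate | CC(C)(C)OC(=O)CCCCCCc1oc(OC)c(C)c(=O)c1C
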